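(5R)-2-(Hydroxymethyl)-1,3-dimethoxy-5-octyl-5,6,7,8-tetrahydroquinolin-4(1H)-one: route proposal (ring A = N-methoxy-4-pyridone, ring B = carbocycle; quinolinone locants throughout).

- Target 14 ← desilylation and side-chain hydrogenation of alkenyl compound 12.
- 12 ← one-step [4+2] carboannulation of dibromide 9 with (3E)-deca-1,3-diene 11: C7–C6 by radical addition, C4a–C5 by enantioselective aryl–allyl coupling at nickel.
- Enabling feature: C4a is an sp2 carbon α to the C4 carbonyl (easily brominated, oxidative-addition site) and C7 is a primary carbon two atoms from C8a. The C5–C6 edge of ring B therefore maps onto the terminal C=C of a diene, whose second C=C (C1'–C2' of the side chain) is a traceless activator.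
- 9 ← ring bromination and Appel reaction of pyridone 7 ← O-to-N ring-atom exchange (MeONH2) on pyranone 6 ← lateral and ring hydroxymethylation, O-methylation and silylation of allomaltol 1.
- Ring order: pyranone (purchased) → ring A by atom exchange → ring B last, in the key step.

Key step: step 9

Assumption: the sense of induction of the chiral nickel catalyst in step 9 cannot be predicted with certainty, so the ligand antipode that gives the 5S product 12 is fixed in a first screen; allomaltol and (2E)-non-2-enal are taken as purchased.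

Step 1
Reactants: 1 allomaltol (5-hydroxy-2-methyl-4H-pyran-4-one)
Product: 2 3-hydroxy-2-(hydroxymethyl)-6-methyl-4H-pyran-4-one
Conditions: 37% aq CH2O, NaOH (1.1 equiv), H2O, rt; HCl to pH 2
Reagents that add atoms: formaldehyde, C=O
Why: Base-mediated aldol-type hydroxymethylation of the enolised 3-hydroxy-4-pyranone occurs at the only free position ortho to the hydroxyl group, a known reaction of this compound.

Step 2
Reactants: 2 3-hydroxy-2-(hydroxymethyl)-6-methyl-4H-pyran-4-one
Product: 3 2-(hydroxymethyl)-3-methoxy-6-methyl-4H-pyran-4-one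
Conditions: MeI, K2CO3, acetone, reflux
Reagents that add atoms: iodomethane, CI
Why: Williamson O-methylation under weak base should alkylate only the acidic enolic hydroxyl and leave the primary alcohol untouched.

Step 3
Reactants: 3 2-(hydroxymethyl)-3-methoxy-6-methyl-4H-pyran-4-one
Product: 4 2-({[tert-butyl(diphenyl)silyl]oxy}methyl)-3-methoxy-6-methyl-4H-pyran-4-one
Conditions: TBDPSCl, imidazole, DMF, rt
Reagents that add atoms: tert-butyl(chloro)diphenylsilane, CC(C)(C)[Si](Cl)(c1ccccc1)c1ccccc1
Why: Standard silylation of a primary alcohol gives a bulky ether that should survive all later steps and shield its own CH2 group from deprotonation in step 4.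

Step 4
Reactants: 4 2-({[tert-butyl(diphenyl)silyl]oxy}methyl)-3-methoxy-6-methyl-4H-pyran-4-one
Product: 6 2-({[tert-butyl(diphenyl)silyl]oxy}methyl)-6-(2-hydroxyethyl)-3-methoxy-4H-pyran-4-one, via lithium dienolate 5 (not isolated)
Conditions: LiHMDS (1.1 equiv), THF, −78 °C; CH2O gas (from paraformaldehyde, 160 °C), −78 → −20 °C; H2O
Reagents that add atoms: formaldehyde, C=O
Why: Lateral (vinylogous) deprotonation of the 6-methyl group of a 4-pyranone gives dienolate 5, whose aldol-type addition to formaldehyde at the exocyclic carbon puts C8 and C7 of the target in place, deprotonation at the hindered silyloxymethyl group being disfavoured.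

Step 5
Reactants: 6 2-({[tert-butyl(diphenyl)silyl]oxy}methyl)-6-(2-hydroxyethyl)-3-methoxy-4H-pyran-4-one
Product: 7 2-({[tert-butyl(diphenyl)silyl]oxy}methyl)-6-(2-hydroxyethyl)-1,3-dimethoxypyridin-4(1H)-one
Conditions: MeONH2·HCl (3 equiv), pyridine, 90 °C, sealed tube
Reagents that add atoms: O-methylhydroxylamine hydrochloride, CON.Cl
Why: Ring-atom exchange of a 4-pyranone by an amine (conjugate addition, ring opening, recondensation with loss of water) is the classical pyranone-to-pyridone conversion, run here with methoxyamine so that the N–OMe group arrives with the nitrogen.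

Step 6
Reactants: 7 2-({[tert-butyl(diphenyl)silyl]oxy}methyl)-6-(2-hydroxyethyl)-1,3-dimethoxypyridin-4(1H)-one
Product: 8 5-bromo-2-({[tert-butyl(diphenyl)silyl]oxy}methyl)-6-(2-hydroxyethyl)-1,3-dimethoxypyridin-4(1H)-one
Conditions: NBS (1.05 equiv), MeCN, 0 °C, dark
Reagents that add atoms: N-bromosuccinimide, O=C1CCC(=O)N1Br
Why: Electrophilic bromination of the vinylogous amide should occur at its α-carbon C5, the only ring C–H, which is far more nucleophilic in the pyridone than in the pyranone.

Step 7
Reactants: 8 5-bromo-2-({[tert-butyl(diphenyl)silyl]oxy}methyl)-6-(2-hydroxyethyl)-1,3-dimethoxypyridin-4(1H)-one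
Product: 9 5-bromo-6-(2-bromoethyl)-2-({[tert-butyl(diphenyl)silyl]oxy}methyl)-1,3-dimethoxypyridin-4(1H)-one
Conditions: CBr4, PPh3, CH2Cl2, 0 °C
Reagents that add atoms: carbon tetrabromide, BrC(Br)(Br)Br
Why: The Appel reaction converts the primary alcohol into the bromide under neutral conditions, which avoids base-induced loss of HBr to the vinylpyridone.

Step 8
Reactants: 10 (2E)-non-2-enal
Product: 11 (3E)-deca-1,3-diene
Conditions: Ph3PCH3Br, KOtBu, THF, 0 °C → rt
Reagents that add atoms: methyltriphenylphosphonium bromide, C[P+](c1ccccc1)(c1ccccc1)c1ccccc1.[Br-]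
Why: Wittig methylenation with the non-stabilised ylide converts the aldehyde into a terminal alkene without touching the E-configured double bond.

Step 9
Reactants: 9 5-bromo-6-(2-bromoethyl)-2-({[tert-butyl(diphenyl)silyl]oxy}methyl)-1,3-dimethoxypyridin-4(1H)-one; 11 (3E)-deca-1,3-diene
Product: 12 (5S)-2-({[tert-butyl(diphenyl)silyl]oxy}methyl)-1,3-dimethoxy-5-[(1E)-oct-1-en-1-yl]-5,6,7,8-tetrahydroquinolin-4(1H)-one
Conditions: NiBr2·glyme (10 mol %), (S,S)-iPr-BiOX (12 mol %, antipode fixed by screening), Mn powder (3 equiv), 11 (3 equiv), DMA, 0 °C, slow addition of 9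
Reagents that add atoms: none
Why: Proposed new method: in this nickel-catalysed enantioselective reductive carboannulation, zerovalent nickel inserts into the C4a–Br bond of 9, a monovalent nickel species abstracts bromine from C7, the primary C7 radical adds to the unsubstituted terminus of diene 11 (C7–C6 bond), and the allyl radical so formed is captured by the tethered aryl–nickel unit, reductive elimination from trivalent nickel then forming C4a–C5; the closest known reaction types are the three-component nickel-catalysed reductive 1,2-alkylarylation of 1,3-dienes and alkenes with alkyl and aryl halides and the enantioconvergent nickel-catalysed reductive arylation of secondary benzylic or allylic radicals with BiOX-type ligands. Ring B closes as a six-membered ring by inner-sphere C(sp2)–C(sp3) reductive elimination at the proximal allyl carbon of a seven-membered aryl–allyl nickelacycle, coupling at the distal allyl carbon being excluded because it would give an eight-membered ring holding an E-alkene. The C5 stereocentre is set in this reductive elimination under control of the chiral ligand: the planar allyl radical is captured reversibly and the allyl–nickel isomers interconvert, so both faces should funnel into one configuration, the ligand antipode being chosen to give 5S. The step needs chemoselectivity (oxidative addition at the sp2 C–Br, halogen abstraction at the sp3 C–Br), regioselective radical addition (secured by the terminal CH2 of the diene and the allylic stabilisation of the adduct radical, which also makes addition fast enough to outrun reduction or β-hydride loss) and intramolecular capture over oligomerisation (secured by slow addition of 9 and excess diene). The E/Z purity of the diene is irrelevant because the side-chain alkene is saturated in step 10.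

Step 10
Reactants: 12 (5S)-2-({[tert-butyl(diphenyl)silyl]oxy}methyl)-1,3-dimethoxy-5-[(1E)-oct-1-en-1-yl]-5,6,7,8-tetrahydroquinolin-4(1H)-one
Product: 13 (5R)-2-({[tert-butyl(diphenyl)silyl]oxy}methyl)-1,3-dimethoxy-5-octyl-5,6,7,8-tetrahydroquinolin-4(1H)-one
Conditions: H2 (1–3 atm), RhCl(PPh3)3 (5 mol %), PhH/EtOH 1:1, rt
Reagents that add atoms: none
Why: Homogeneous hydrogenation with Wilkinson's catalyst should saturate the disubstituted side-chain alkene without double-bond migration toward C5 and without cleaving the N–OMe bond, so the stereocentre is kept and its descriptor changes from S to R only because the CIP priorities change.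

Step 11
Reactants: 13 (5R)-2-({[tert-butyl(diphenyl)silyl]oxy}methyl)-1,3-dimethoxy-5-octyl-5,6,7,8-tetrahydroquinolin-4(1H)-one
Product: 14 (5R)-2-(hydroxymethyl)-1,3-dimethoxy-5-octyl-5,6,7,8-tetrahydroquinolin-4(1H)-one
Conditions: TBAF, THF, 0 °C → rt
Reagents that add atoms: none
Why: Fluoride-mediated cleavage of the silyl ether should free the primary alcohol without affecting the N-methoxy pyridone or the C5 stereocentre.

Compound list
1 | allomaltol (5-hydroxy-2-methyl-4H-pyran-4-one) | Cc1cc(=O)c(O)co1 | starting material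
2 | 3-hydroxy-2-(hydroxymethyl)-6-methyl-4H-pyran-4-one | Cc1cc(=O)c(O)c(CO)o1 | intermediate
3 | 2-(hydroxymethyl)-3-methoxy-6-methyl-4H-pyran-4-one | Cc1cc(=O)c(OC)c(CO)o1 | intermediate
4 | 2-({[tert-butyl(diphenyl)silyl]oxy}methyl)-3-methoxy-6-methyl-4H-pyran-4-one | Cc1cc(=O)c(OC)c(CO[Si](c2ccccc2)(c2ccccc2)C(C)(C)C)o1 | intermediate
5 | lithium dienolate of 4 (6-lithiomethyl form) | [Li]Cc1cc(=O)c(OC)c(CO[Si](c2ccccc2)(c2ccccc2)C(C)(C)C)o1 | intermediate
6 | 2-({[tert-butyl(diphenyl)silyl]oxy}methyl)-6-(2-hydroxyethyl)-3-methoxy-4H-pyran-4-one | OCCc1cc(=O)c(OC)c(CO[Si](c2ccccc2)(c2ccccc2)C(C)(C)C)o1 | intermediate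
7 | 2-({[tert-butyl(diphenyl)silyl]oxy}methyl)-6-(2-hydroxyethyl)-1,3-dimethoxypyridin-4(1H)-one | OCCc1cc(=O)c(OC)c(CO[Si](c2ccccc2)(c2ccccc2)C(C)(C)C)n1OC | intermediate
8 | 5-bromo-2-({[tert-butyl(diphenyl)silyl]oxy}methyl)-6-(2-hydroxyethyl)-1,3-dimethoxypyridin-4(1H)-one | OCCc1c(Br)c(=O)c(OC)c(CO[Si](c2ccccc2)(c2ccccc2)C(C)(C)C)n1OC | intermediate
9 | 5-bromo-6-(2-bromoethyl)-2-({[tert-butyl(diphenyl)silyl]oxy}methyl)-1,3-dimethoxypyridin-4(1H)-one | BrCCc1c(Br)c(=O)c(OC)c(CO[Si](c2ccccc2)(c2ccccc2)C(C)(C)C)n1OC | intermediate
10 | (2E)-non-2-enal | CCCCCC/C=C/C=O | starting material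
11 | (3E)-deca-1,3-diene | C=C/C=C/CCCCCC | intermediate
12 | (5S)-2-({[tert-butyl(diphenyl)silyl]oxy}methyl)-1,3-dimethoxy-5-[(1E)-oct-1-en-1-yl]-5,6,7,8-tetrahydroquinolin-4(1H)-one | CCCCCC/C=C/[C@@H]1CCCc2c1c(=O)c(OC)c(CO[Si](c3ccccc3)(c3ccccc3)C(C)(C)C)n2OC | intermediate
13 | (5R)-2-({[tert-butyl(diphenyl)silyl]oxy}methyl)-1,3-dimethoxy-5-octyl-5,6,7,8-tetrahydroquinolin-4(1H)-one | CCCCCCCC[C@@H]1CCCc2c1c(=O)c(OC)c(CO[Si](c3ccccc3)(c3ccccc3)C(C)(C)C)n2OC | intermediate
14 | (5R)-2-(hydroxymethyl)-1,3-dimethoxy-5-octyl-5,6,7,8-tetrahydroquinolin-4(1H)-one | CCCCCCCC[C@@H]1CCCc2c1c(=O)c(OC)c(CO)n2OC | target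

Total step count: 11. Longest linear sequence: 10 (steps 1–7 and 9–11; step 8 is a one-step side branch).

Steps most likely to fail

Step 9 (proposed new method). The C7 radical may be reduced or captured by nickel before it adds to the diene. The allyl radical may couple with an aryl–nickel unit of a second molecule, giving oligomers. β-Hydride loss may give the 6-vinyl compound, low-valent nickel may cleave the N–OMe bond, or the reductive elimination may show poor facial selectivity. The fallback uses known chemistry only, sets out from 7 and comes back at 13. Pyridone 7 is converted under Appel conditions (CBr4, PPh3, CH2Cl2) into 6-(2-bromoethyl)-2-({[tert-butyl(diphenyl)silyl]oxy}methyl)-1,3-dimethoxypyridin-4(1H)-one F1. This alkylates purchased ethyl 3-oxoundecanoate (K2CO3, acetone; directly or through elimination and conjugate addition) to give keto ester F2. Saponification and decarboxylation (LiOH, aq THF; then AcOH, 50 °C) should give the δ-keto pyridone F3. Acid-mediated cyclodehydration (TsOH, toluene, Dean–Stark), in which the nucleophilic C5–H carbon of the vinylogous amide attacks the ketone, should close ring B as the 5-octyl-7,8-dihydroquinolinone F4. Iridium-catalysed asymmetric hydrogenation of this 1-alkyl-3,4-dihydronaphthalene-type olefin ([Ir(cod)(L)]BArF, L = chiral PHOX-type N,P ligand, H2 50 bar, CH2Cl2) then sets C5 and gives 13.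

Step 5. Conjugate addition of the weakly basic alkoxyamine to the 2,6-dialkylated pyranone may stall, attack may divert to the C4 carbonyl (oxime ether formation), or prolonged heating with pyridinium chloride may erode the silyl ether. The fallback sets out from 6 and comes back at 7. The less hindered hydroxylamine (NH2OH·HCl, NaOAc, aq EtOH, 70 °C) performs the ring-atom exchange to give the N-hydroxypyridone F5. The N–O–CH3 bond is then made by alkylation of the acidic N-hydroxy group (MeI, K2CO3, DMF, rt), the primary alcohol being left alone, to give 7.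

Step 4. Deprotonation may compete at the silyloxymethyl carbon (followed by silyl migration from oxygen to carbon), or formaldehyde may add twice. The fallback sets out from 4 and comes back at 6. Condensation of the 6-methyl group with DMF dimethyl acetal (neat, 110 °C) needs no strong base and should select the unhindered methyl group, giving the enamine F6. Hydrolysis (aq AcOH, THF) gives the pyranylacetaldehyde F7, which is reduced without isolation (NaBH4, MeOH, 0 °C) to 6.

Further compounds
F1 | step 9 | 6-(2-bromoethyl)-2-({[tert-butyl(diphenyl)silyl]oxy}methyl)-1,3-dimethoxypyridin-4(1H)-one | BrCCc1cc(=O)c(OC)c(CO[Si](c2ccccc2)(c2ccccc2)C(C)(C)C)n1OC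
F2 | step 9 | ethyl 2-{2-[6-({[tert-butyl(diphenyl)silyl]oxy}methyl)-1,5-dimethoxy-4-oxo-1,4-dihydropyridin-2-yl]ethyl}-3-oxoundecanoate | CCCCCCCCC(=O)C(CCc1cc(=O)c(OC)c(CO[Si](c2ccccc2)(c2ccccc2)C(C)(C)C)n1OC)C(=O)OCC
F3 | step 9 | 2-({[tert-butyl(diphenyl)silyl]oxy}methyl)-1,3-dimethoxy-6-(4-oxododecyl)pyridin-4(1H)-one | CCCCCCCCC(=O)CCCc1cc(=O)c(OC)c(CO[Si](c2ccccc2)(c2ccccc2)C(C)(C)C)n1OC
F4 | step 9 | 2-({[tert-butyl(diphenyl)silyl]oxy}methyl)-1,3-dimethoxy-5-octyl-7,8-dihydroquinolin-4(1H)-one | CCCCCCCCC1=CCCc2c1c(=O)c(OC)c(CO[Si](c3ccccc3)(c3ccccc3)C(C)(C)C)n2OC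
F5 | step 5 | 2-({[tert-butyl(diphenyl)silyl]oxy}methyl)-1-hydroxy-6-(2-hydroxyethyl)-3-methoxypyridin-4(1H)-one | OCCc1cc(=O)c(OC)c(CO[Si](c2ccccc2)(c2ccccc2)C(C)(C)C)n1O
F6 | step 4 | 2-({[tert-butyl(diphenyl)silyl]oxy}methyl)-6-[(E)-2-(dimethylamino)ethenyl]-3-methoxy-4H-pyran-4-one | CN(C)/C=C/c1cc(=O)c(OC)c(CO[Si](c2ccccc2)(c2ccccc2)C(C)(C)C)o1
F7 | step 4 | [6-({[tert-butyl(diphenyl)silyl]oxy}methyl)-5-methoxy-4-oxo-4H-pyran-2-yl]acetaldehyde | O=CCc1cc(=O)c(OC)c(CO[Si](c2ccccc2)(c2ccccc2)C(C)(C)C)o1
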